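**Retrosynthetic overview**
- Target 17 comes from 14 by methylation of the free 7-OH and hydrogenolysis of the two benzyl ethers (3-OH and 3′-OH).
- Ring A of 14 is cut at C7–C8 and C5–C6. Along C5–C8 the hydroxylated carbons C5 and C7 (former carbonyl carbons) alternate with the methoxylated carbons C6 and C8. C5 is therefore the ester carbon and C8 the methoxymethyl carbon of pyranone 10, and C6–C7 come from methyl methoxyacetate 11.
- Pyranone 10 (ring C carrying ring B) comes from triketo ester 9 by cyclodehydration; 9 from diketo ester 7 and methoxyacetyl chloride; 7 from the dianion aldol of keto ester 4 with aldehyde 3, then oxidation.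
- Ring order: ring B is bought, ring C is closed in step 5, ring A is folded onto it in step 6.

Key step: step 6

Remark: 6, 7, 9 and 13 are racemic (6 also a diastereomeric mixture) and are used as such, because every sp3 stereocenter is erased before the achiral target.

Step 1
Reactants: 1 3-hydroxy-4,5-dimethoxybenzaldehyde; 2 benzyl bromide
Product: 3 3-(benzyloxy)-4,5-dimethoxybenzaldehyde
Conditions: BnBr (1.2 equiv), K2CO3 (1.5 equiv), DMF, 60 °C
Reagents that add atoms: benzyl bromide (2), BrCc1ccccc1
Why: Williamson ether synthesis on the only phenol, with an aldehyde that has no enolisable position and is inert to carbonate.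

Step 2
Reactants: 4 ethyl 4-(benzyloxy)-3-oxobutanoate; 3 3-(benzyloxy)-4,5-dimethoxybenzaldehyde
Product: 6 ethyl 4-(benzyloxy)-5-[3-(benzyloxy)-4,5-dimethoxyphenyl]-5-hydroxy-3-oxopentanoate (racemic mixture of diastereomers), via dilithio dianion 5 (not isolated)
Conditions: LiN(i-Pr)2 (2.2 equiv), THF, −78 to −20 °C; 3, −78 °C; AcOH, −78 °C
Reagents that add atoms: none
Why: Weiler-type β-keto ester dianion aldol addition, in which the less stabilised charge on the benzyloxy-bearing γ-carbon is the one that adds to the aldehyde; the two new stereocenters form without control, which is harmless because both carbons become sp2 by step 5.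

Step 3
Reactants: 6 ethyl 4-(benzyloxy)-5-[3-(benzyloxy)-4,5-dimethoxyphenyl]-5-hydroxy-3-oxopentanoate
Product: 7 ethyl 4-(benzyloxy)-5-[3-(benzyloxy)-4,5-dimethoxyphenyl]-3,5-dioxopentanoate (keto/enol mixture)
Conditions: Dess–Martin periodinane (1.3 equiv), CH2Cl2, 0 °C to rt
Reagents that add atoms: none
Why: Dess–Martin oxidation of the benzylic secondary alcohol to the aryl ketone under near-neutral conditions, the usual way from δ-hydroxy-β-keto esters to 3,5-diketo esters, leaving both benzyl ethers untouched.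

Step 4
Reactants: 7 ethyl 4-(benzyloxy)-5-[3-(benzyloxy)-4,5-dimethoxyphenyl]-3,5-dioxopentanoate; 8 methoxyacetyl chloride
Product: 9 ethyl 4-(benzyloxy)-5-[3-(benzyloxy)-4,5-dimethoxyphenyl]-2-(methoxyacetyl)-3,5-dioxopentanoate (enolised tricarbonyl)
Conditions: MgCl2 (1.1 equiv), pyridine (2.2 equiv), CH2Cl2, 0 °C; 8 (1.05 equiv), 0 °C to rt; 1 M HCl wash
Reagents that add atoms: methoxyacetyl chloride (8), COCC(=O)Cl
Why: Rathke-type soft-enolisation C-acylation, in which only the C2 methylene can end as a stable magnesium tricarbonyl chelate, the C4 methine is too hindered for quaternisation, and an acyl group that lands on a diketone enol oxygen can migrate to C2 through a six-membered transition state (Baker–Venkataraman type).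

Step 5
Reactants: 9 ethyl 4-(benzyloxy)-5-[3-(benzyloxy)-4,5-dimethoxyphenyl]-2-(methoxyacetyl)-3,5-dioxopentanoate
Product: 10 ethyl 5-(benzyloxy)-6-[3-(benzyloxy)-4,5-dimethoxyphenyl]-2-(methoxymethyl)-4-oxo-4H-pyran-3-carboxylate
Conditions: p-TsOH·H2O (0.1 equiv), toluene, 80 °C, 4 Å molecular sieves
Reagents that add atoms: none
Why: Acid-catalysed cyclodehydration of a 1,3,5-triketone to a 4-pyranone (enol oxygen of one terminal ketone adds to the other, then water is lost), which should be faster than lactonisation onto the less electrophilic ester and mild enough for both benzyl ethers.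

Step 6
Reactants: 10 ethyl 5-(benzyloxy)-6-[3-(benzyloxy)-4,5-dimethoxyphenyl]-2-(methoxymethyl)-4-oxo-4H-pyran-3-carboxylate; 11 methyl methoxyacetate
Product: 14 3-(benzyloxy)-2-[3-(benzyloxy)-4,5-dimethoxyphenyl]-5,7-dihydroxy-6,8-dimethoxy-4H-chromen-4-one, via lateral lithio anion 12 (not isolated), via Claisen ketone 13 (not isolated)
Conditions: LiN(i-Pr)2 (1.1 equiv), THF, −78 °C; 11 (1.3 equiv), −78 °C; LiN(i-Pr)2 (3.0 equiv), −78 to 0 °C; then 1 M HCl
Reagents that add atoms: methyl methoxyacetate (11), COCC(=O)OC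
Why: Proposed new method: the CH2 of the 2-methoxymethyl group is γ to both the C4 carbonyl and the C3 ester through the C2=C3 double bond, so LiN(i-Pr)2 should give the lateral dienolate 12, which adds to the α-alkoxy-activated ester carbonyl of 11 (Claisen condensation, C7–C8 bond) and, after loss of methoxide, gives ketone 13 as its enolate. Excess amide base should then remove a proton from the terminal CH2OMe of that enolate, and the terminal carbon of the dianion attacks the adjacent C3 ester (Dieckmann condensation, C5–C6 bond); loss of ethoxide and two enolisations give the aromatic 5,7-diol. The closest known reaction types are the lateral lithiation–acylation of 2-alkyl-4-pyranones and the acylation of ortho-toluate or homophthalate anions followed by Dieckmann closure to naphthalene-1,3-diols, as used in polyketide-type arene syntheses. Ring A closes in a 6-exo-trig mode by attack of an enolate carbon on the ester carbonyl, driven by aromatisation, and no stereocenter is created. Two selectivities are required: the base must abstract the lateral CH2 proton in preference to a benzylic OCH2 proton, which follows from its conjugation with two carbonyl groups, and the keto ester must close through carbon and not through the enolate oxygen (enol lactone), which the dianion generated with excess base should secure because its terminal carbon is the most nucleophilic site. Chelation of lithium by the α-methoxy group of 11 should hold the tetrahedral adduct at −78 °C until the second charge of base is present, so that the acidic ketone does not quench unreacted 12.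

Step 7
Reactants: 14 3-(benzyloxy)-2-[3-(benzyloxy)-4,5-dimethoxyphenyl]-5,7-dihydroxy-6,8-dimethoxy-4H-chromen-4-one; 15 dimethyl sulfate
Product: 16 3-(benzyloxy)-2-[3-(benzyloxy)-4,5-dimethoxyphenyl]-5-hydroxy-6,7,8-trimethoxy-4H-chromen-4-one
Conditions: Me2SO4 (1.1 equiv), K2CO3 (1.5 equiv), acetone, rt to 40 °C
Reagents that add atoms: dimethyl sulfate (15), COS(=O)(=O)OC
Why: Williamson-type O-methylation of the free, acidic 7-OH (para to the C4 carbonyl), while the 5-OH is held in a hydrogen bond to the C4 carbonyl and should stay unmethylated with one equivalent of reagent and a weak base.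

Step 8
Reactants: 16 3-(benzyloxy)-2-[3-(benzyloxy)-4,5-dimethoxyphenyl]-5-hydroxy-6,7,8-trimethoxy-4H-chromen-4-one
Product: 17 3-demethyldigicitrin, 3,5-dihydroxy-2-(3-hydroxy-4,5-dimethoxyphenyl)-6,7,8-trimethoxy-4H-chromen-4-one
Conditions: H2 (1 atm), 10% Pd/C, EtOAc–MeOH, rt
Reagents that add atoms: none
Why: Heterogeneous hydrogenolysis of both O-benzyl groups (enol ether at C3, aryl ether at C3′) under conditions at which the chromone C2–C3 double bond and the methyl ethers are stable.

**Compound list**
1 | 3-hydroxy-4,5-dimethoxybenzaldehyde | COc1cc(C=O)cc(O)c1OC | starting material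
2 | benzyl bromide | BrCc1ccccc1 | starting material
3 | 3-(benzyloxy)-4,5-dimethoxybenzaldehyde | COc1cc(C=O)cc(OCc2ccccc2)c1OC | intermediate
4 | ethyl 4-(benzyloxy)-3-oxobutanoate | CCOC(=O)CC(=O)COCc1ccccc1 | starting material
5 | dilithio dianion of 4 (dilithium dienediolate, not isolated) | [Li+].[Li+].CCOC([O-])=CC([O-])=COCc1ccccc1 | intermediate
6 | ethyl 4-(benzyloxy)-5-[3-(benzyloxy)-4,5-dimethoxyphenyl]-5-hydroxy-3-oxopentanoate (racemic, diastereomeric mixture) | CCOC(=O)CC(=O)C(OCc1ccccc1)C(O)c1cc(OC)c(OC)c(OCc2ccccc2)c1 | intermediate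
7 | ethyl 4-(benzyloxy)-5-[3-(benzyloxy)-4,5-dimethoxyphenyl]-3,5-dioxopentanoate (racemic, enolisable) | CCOC(=O)CC(=O)C(OCc1ccccc1)C(=O)c1cc(OC)c(OC)c(OCc2ccccc2)c1 | intermediate
8 | methoxyacetyl chloride | COCC(=O)Cl | starting material
9 | ethyl 4-(benzyloxy)-5-[3-(benzyloxy)-4,5-dimethoxyphenyl]-2-(methoxyacetyl)-3,5-dioxopentanoate (racemic, enolised) | CCOC(=O)C(C(=O)COC)C(=O)C(OCc1ccccc1)C(=O)c1cc(OC)c(OC)c(OCc2ccccc2)c1 | intermediate
10 | ethyl 5-(benzyloxy)-6-[3-(benzyloxy)-4,5-dimethoxyphenyl]-2-(methoxymethyl)-4-oxo-4H-pyran-3-carboxylate | COCc1oc(-c2cc(OC)c(OC)c(OCc3ccccc3)c2)c(OCc2ccccc2)c(=O)c1C(=O)OCC | intermediate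
11 | methyl methoxyacetate | COCC(=O)OC | starting material
12 | lateral lithio anion of 10 (lithium dienolate, not isolated) | [Li+].CO[CH-]c1oc(-c2cc(OC)c(OC)c(OCc3ccccc3)c2)c(OCc2ccccc2)c(=O)c1C(=O)OCC | intermediate
13 | ethyl 5-(benzyloxy)-6-[3-(benzyloxy)-4,5-dimethoxyphenyl]-2-(1,3-dimethoxy-2-oxopropyl)-4-oxo-4H-pyran-3-carboxylate (racemic, not isolated) | COCC(=O)C(OC)c1oc(-c2cc(OC)c(OC)c(OCc3ccccc3)c2)c(OCc2ccccc2)c(=O)c1C(=O)OCC | intermediate
14 | 3-(benzyloxy)-2-[3-(benzyloxy)-4,5-dimethoxyphenyl]-5,7-dihydroxy-6,8-dimethoxy-4H-chromen-4-one | COc1cc(-c2oc3c(OC)c(O)c(OC)c(O)c3c(=O)c2OCc2ccccc2)cc(OCc2ccccc2)c1OC | intermediate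
15 | dimethyl sulfate | COS(=O)(=O)OC | starting material
16 | 3-(benzyloxy)-2-[3-(benzyloxy)-4,5-dimethoxyphenyl]-5-hydroxy-6,7,8-trimethoxy-4H-chromen-4-one | COc1cc(-c2oc3c(OC)c(OC)c(OC)c(O)c3c(=O)c2OCc2ccccc2)cc(OCc2ccccc2)c1OC | intermediate
17 | 3-demethyldigicitrin, 3,5-dihydroxy-2-(3-hydroxy-4,5-dimethoxyphenyl)-6,7,8-trimethoxy-4H-chromen-4-one | COc1cc(-c2oc3c(OC)c(OC)c(OC)c(O)c3c(=O)c2O)cc(O)c1OC | target

**Step count**
Total steps: 8. Longest linear sequence: 8 steps (1 to 17).

**Steps most likely to fail**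

Step 6 (the proposed new method). The lateral anion may be quenched by proton transfer from the newly formed ketone, the ester 11 may be enolised and self-condense, or the keto ester may close through the enolate oxygen and not through carbon. The fallback uses known flavone chemistry; it sets out from 3 and comes back at 17.
- Claisen–Schmidt condensation of 3 with 1-(2-hydroxy-3,4,5,6-tetramethoxyphenyl)ethanone F1 (KOH, EtOH, rt) should give the chalcone (E)-3-[3-(benzyloxy)-4,5-dimethoxyphenyl]-1-(2-hydroxy-3,4,5,6-tetramethoxyphenyl)prop-2-en-1-one F2.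
- Oxidative cyclisation (catalytic I2, DMSO, 120 °C) should give the flavone 2-[3-(benzyloxy)-4,5-dimethoxyphenyl]-5,6,7,8-tetramethoxy-4H-chromen-4-one F3.
- Epoxidation of the C2–C3 double bond with dimethyldioxirane (acetone–CH2Cl2, 0 °C), then acid-catalysed opening of the epoxide (p-TsOH), should give the flavonol 2-[3-(benzyloxy)-4,5-dimethoxyphenyl]-3-hydroxy-5,6,7,8-tetramethoxy-4H-chromen-4-one F4.
- BCl3 (CH2Cl2, −78 to 0 °C) should then remove the 5-O-methyl group peri to the carbonyl (chelation control) together with the 3′-O-benzyl group, arriving at 17.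

Step 4. Acylation may occur at the C4 methine or stay on a diketone enol oxygen without migration, and the acyl group may be lost again on work-up. The fallback installs the methoxyacetyl group while only one 1,3-dicarbonyl site exists; it sets out from 6 and comes back at 10.
- Silylation of the alcohol (Et3SiCl, imidazole, CH2Cl2, 0 °C) should give ethyl 4-(benzyloxy)-5-[3-(benzyloxy)-4,5-dimethoxyphenyl]-3-oxo-5-[(triethylsilyl)oxy]pentanoate F5.
- C-acylation with 8 (MgCl2, pyridine, CH2Cl2) should give ethyl 4-(benzyloxy)-5-[3-(benzyloxy)-4,5-dimethoxyphenyl]-2-(methoxyacetyl)-3-oxo-5-[(triethylsilyl)oxy]pentanoate F6.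
- Wet trifluoroacetic acid in CH2Cl2 should remove the silyl group and close the freed alcohol onto the methoxyacetyl ketone with loss of water, giving ethyl 5-(benzyloxy)-6-[3-(benzyloxy)-4,5-dimethoxyphenyl]-2-(methoxymethyl)-4-oxo-5,6-dihydro-4H-pyran-3-carboxylate F7.
- Dehydrogenation with DDQ (dioxane, 90 °C), as in flavanone-to-flavone oxidations, should give 10.

Step 7. Site selectivity may be lost (the 5-OH is methylated too), or the 7-OH, flanked by two methoxy groups, may react incompletely. The fallback replaces selective methylation by exhaustive methylation and chelation-controlled dealkylation; it sets out from 14 and comes back at 17.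
- Exhaustive methylation (excess MeI, K2CO3, DMF, 60 °C) should give 3-(benzyloxy)-2-[3-(benzyloxy)-4,5-dimethoxyphenyl]-5,6,7,8-tetramethoxy-4H-chromen-4-one F8.
- BCl3 (CH2Cl2, −78 to 0 °C) should cleave the peri 5-O-methyl group selectively and both benzyl ethers, giving 17 directly.

Further compounds
F1 | step 6 | 1-(2-hydroxy-3,4,5,6-tetramethoxyphenyl)ethanone (additional starting material) | CC(=O)c1c(O)c(OC)c(OC)c(OC)c1OC
F2 | step 6 | (E)-3-[3-(benzyloxy)-4,5-dimethoxyphenyl]-1-(2-hydroxy-3,4,5,6-tetramethoxyphenyl)prop-2-en-1-one | COc1cc(/C=C/C(=O)c2c(O)c(OC)c(OC)c(OC)c2OC)cc(OCc2ccccc2)c1OC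
F3 | step 6 | 2-[3-(benzyloxy)-4,5-dimethoxyphenyl]-5,6,7,8-tetramethoxy-4H-chromen-4-one | COc1cc(-c2cc(=O)c3c(OC)c(OC)c(OC)c(OC)c3o2)cc(OCc2ccccc2)c1OC
F4 | step 6 | 2-[3-(benzyloxy)-4,5-dimethoxyphenyl]-3-hydroxy-5,6,7,8-tetramethoxy-4H-chromen-4-one | COc1cc(-c2oc3c(OC)c(OC)c(OC)c(OC)c3c(=O)c2O)cc(OCc2ccccc2)c1OC
F5 | step 4 | ethyl 4-(benzyloxy)-5-[3-(benzyloxy)-4,5-dimethoxyphenyl]-3-oxo-5-[(triethylsilyl)oxy]pentanoate (racemic, diastereomeric mixture) | CCOC(=O)CC(=O)C(OCc1ccccc1)C(O[Si](CC)(CC)CC)c1cc(OC)c(OC)c(OCc2ccccc2)c1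
F6 | step 4 | ethyl 4-(benzyloxy)-5-[3-(benzyloxy)-4,5-dimethoxyphenyl]-2-(methoxyacetyl)-3-oxo-5-[(triethylsilyl)oxy]pentanoate (racemic, diastereomeric mixture) | CCOC(=O)C(C(=O)COC)C(=O)C(OCc1ccccc1)C(O[Si](CC)(CC)CC)c1cc(OC)c(OC)c(OCc2ccccc2)c1
F7 | step 4 | ethyl 5-(benzyloxy)-6-[3-(benzyloxy)-4,5-dimethoxyphenyl]-2-(methoxymethyl)-4-oxo-5,6-dihydro-4H-pyran-3-carboxylate (racemic, diastereomeric mixture) | CCOC(=O)C1=C(COC)OC(c2cc(OC)c(OC)c(OCc3ccccc3)c2)C(OCc2ccccc2)C1=O
F8 | step 7 | 3-(benzyloxy)-2-[3-(benzyloxy)-4,5-dimethoxyphenyl]-5,6,7,8-tetramethoxy-4H-chromen-4-one | COc1cc(-c2oc3c(OC)c(OC)c(OC)c(OC)c3c(=O)c2OCc2ccccc2)cc(OCc2ccccc2)c1OC
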